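## Retrosynthetic overview
1. The target comes from the 2,9-dione by reagent-controlled 1,2-reduction of the C9 enone, which sets 9R last. The conjugated isopropylidene ketone comes from a 2-hydroxy-1-isopropenyl macrocycle by oxidation and olefin conjugation.
2. Key disconnection C1–C2: the terminal isopropylidene π-bond attacks electrophilic C2 with charge build-up at C15. This is the bond and polarity of the geranylgeranyl → cembrenyl cation closure, run here as a Lewis-acid carbonyl-ene macrocyclisation of a fully oxygenated acyclic epoxy aldehyde.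
3. The acyclic chain is cut at C9–C10. One half is a dialkylzinc from (R)-linalyl acetate (C1, C10–C17 and C20; brings 12R and the acetate). The other is a C10 enal from geraniol (C2–C9, C18, C19).
4. The oxirane comes from O-transfer to the E-C3=C4 olefin (Sharpless epoxidation of geraniol, sets 3R,4S). The C9 oxygen and 7E geometry come from SeO2 allylic oxidation.
5. Ring order: oxirane first (step 2), 14-membered carbocycle second (step 6).

Assumption: cembrane numbering is used (C1 isopropylidene-bearing carbon, C2 ketone, C3/C4 oxirane, C7=C8, C9 carbinol, C12 acetoxy carbon), so the target is 3R,4S,7E,9R,12R; natural (R)-(−)-linalool is bought at ≥95% ee, and minor diastereomers from the few percent of wrong enantiomers in 2 and 4 are removed by chromatography of 13.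

## Route

Step 1
Reactants: 1 (R)-(−)-linalool [(3R)-3,7-dimethylocta-1,6-dien-3-ol]
Product: 2 (R)-linalyl acetate [(3R)-3,7-dimethylocta-1,6-dien-3-yl acetate]
Conditions: Ac2O (2 equiv), Et3N (3 equiv), DMAP (10 mol %), CH2Cl2, rt
Reagents that add atoms: acetic anhydride CC(=O)OC(C)=O
Why: Steglich-type DMAP-catalysed acylation esterifies this hindered tertiary allylic alcohol without ionising it, and because the C–O bond is never broken the chiral-pool centre (future C12, R) is carried over unchanged.

Step 2
Reactants: 3 geraniol [(2E)-3,7-dimethylocta-2,6-dien-1-ol]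
Product: 4 (2S,3S)-2,3-epoxygeraniol {[(2S,3S)-3-methyl-3-(4-methylpent-3-enyl)oxiran-2-yl]methanol}
Conditions: Ti(OiPr)4 (5 mol %), L-(+)-DET (7 mol %), anhydrous t-BuOOH (1.5 equiv), 4 Å MS, CH2Cl2, −20 °C
Reagents that add atoms: tert-butyl hydroperoxide CC(C)(C)OO
Why: Katsuki–Sharpless asymmetric epoxidation touches only the allylic-alcohol olefin, L-(+)-tartrate gives the (2S,3S)-epoxide (about 91–95% ee), and these centres become C3 (labelled R once C2 is a carbonyl) and C4 (S) with the trans relationship fixed by the E-olefin.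

Step 3
Reactants: 4 (2S,3S)-2,3-epoxygeraniol
Product: 6 (2E)-5-[(2S,3S)-3-(hydroxymethyl)-2-methyloxiran-2-yl]-2-methylpent-2-enal, via allylic alcohol 5 (not isolated)
Conditions: SeO2 (20 mol %), t-BuOOH (2.5 equiv), CH2Cl2, 0 °C → rt; aqueous wash; crude + MnO2 (15 equiv), CH2Cl2, rt
Reagents that add atoms: selenium dioxide O=[Se]=O (oxygen carrier); tert-butyl hydroperoxide CC(C)(C)OO (terminal oxidant)
Why: Riley-type SeO2 allylic oxidation (ene reaction then [2,3]-shift) attacks the only remaining trisubstituted olefin at its E-methyl group and so fixes the 7E geometry, MnO2 then oxidises only the allylic alcohol so that all material converges on the enal, and no stereocentre is formed.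

Step 4
Reactants: 2 (R)-linalyl acetate (5 equiv); 6 epoxy hydroxy enal
Product: 9 (6R,9RS,10E)-9-hydroxy-13-[(2S,3S)-3-(hydroxymethyl)-2-methyloxiran-2-yl]-2,6,10-trimethyltrideca-2,10-dien-6-yl acetate, via alkyldiethylborane 7 (not isolated), via dialkylzinc 8 (not isolated)
Conditions: 2, Et2BH (from BH3·SMe2 + 2 Et3B), 0 °C → rt; Et2Zn (neat), 0 °C, then 0.1 mmHg; Ti(OiPr)4 (2 equiv), (±)-trans-1,2-(TfNH)2-cyclohexane (8 mol %), toluene, −20 °C, add 6; aq NH4Cl
Reagents that add atoms: none
Why: In this Knochel-type sequence the dialkylborane hydroborates the monosubstituted vinyl group far faster than the trisubstituted olefin and places boron on the terminal carbon, boron–zinc exchange gives an ester-tolerant dialkylzinc, and ligand-accelerated titanium-mediated 1,2-addition to the enal forms C9–C10 while surplus reagent merely deprotonates the free OH, the new C9 carbinol being formed without control and erased in step 5.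

Step 5
Reactants: 9 seco-diol (C9 epimers)
Product: 10 (6R,10E)-13-[(2S,3R)-3-formyl-2-methyloxiran-2-yl]-2,6,10-trimethyl-9-oxotrideca-2,10-dien-6-yl acetate
Conditions: Dess–Martin periodinane (3 equiv), pyridine (6 equiv), CH2Cl2, 0 °C → rt; used at once
Reagents that add atoms: none
Why: Dess–Martin oxidation turns the primary epoxy alcohol into the configurationally stable epoxy aldehyde and the allylic carbinol into the enone in one buffered operation, which erases the uncontrolled C9 centre and makes C7=C8 too electron-poor to compete as a π-nucleophile in step 6.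

Step 6
Reactants: 10 keto epoxy aldehyde
Product: 11 (3S,4S,7E,12R)-12-acetoxy-3,4-epoxy-2-hydroxycembra-7,15-dien-9-one (1-isopropenyl-2-carbinol; mixture at C1 and C2)
Conditions: Me2AlCl (4 equiv), CH2Cl2, −78 °C, 10 added by syringe pump over 6 h (final 1 mM), → −40 °C; aq Rochelle salt
Reagents that add atoms: none
Why: Proposed new method: Me2AlCl activates the inductively electron-poor α,β-epoxy aldehyde, the only nucleophilic π-bond left (the terminal isopropylidene) attacks C2 through its less substituted carbon C1 so that charge builds up at tertiary C15 as in the cembrenyl cation, and a methyl proton passes to the aldehyde oxygen through a six-membered transition state to close the 14-membered ring under pseudo-high dilution, with the alcohol–aluminium complex then losing methane so that no Brønsted acid persists; the closest known reaction types are Me2AlCl-promoted type-I carbonyl-ene (Prins) cyclisations and alkylaluminium-chloride-promoted ene macrocyclisations of conjugated ynals bearing the same isopropylidene terminus to 12–14-membered rings; C1 and C2 form as a mixture that does not matter because both become sp2 in step 7, while C3, C4 and C12 are untouched.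

Step 7
Reactants: 11 macrocyclic ene adduct
Product: 13 (3R,4S,7E,12R)-12-acetoxy-3,4-epoxycembra-1(15),7-diene-2,9-dione, via isopropenyl ketone 12 (not isolated)
Conditions: Dess–Martin periodinane (1.5 equiv), pyridine, CH2Cl2, 0 °C → rt; silica plug; DBU (30 mol %), CH2Cl2, 0 °C → rt
Reagents that add atoms: none
Why: Dess–Martin oxidation removes the C2 carbinol centre and DBU then deprotonates the doubly activated C1–H (α-keto and allylic) so that γ-reprotonation moves the olefin into the thermodynamically preferred tetrasubstituted conjugated position (isopulegone-to-pulegone type isomerisation), which removes the C1 centre without touching the oxirane.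

Step 8
Reactants: 13 2,9-dione
Product: 14 target (3R,4S,7E,9R,12R)-12-acetoxy-3,4-epoxy-9-hydroxycembra-1(15),7-dien-2-one
Conditions: (S)-Me-CBS (30 mol %), catecholborane (1.3 equiv), toluene, −78 °C; MeOH, pH 7 buffer
Reagents that add atoms: none
Why: In this Corey–Bakshi–Shibata reduction catecholborane is inert at −78 °C to ketones that do not bind the oxazaborolidine, only the C9 enone offers a small flank (C10H2) for binding whereas C2 is walled in by the tetrasubstituted alkylidene carbon and the trisubstituted oxirane, and with the alkenyl group as the large substituent the (S)-catalyst delivers hydride 1,2 to give 9R (same sense as acetophenone to (R)-1-phenylethanol).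

## Compound list
1 | (R)-(−)-linalool | CC(C)=CCC[C@@](C)(O)C=C | starting material
2 | (R)-linalyl acetate | CC(=O)O[C@](C)(CCC=C(C)C)C=C | intermediate
3 | geraniol | CC(C)=CCC/C(C)=C/CO | starting material
4 | (2S,3S)-2,3-epoxygeraniol | OC[C@@H]1O[C@@]1(C)CCC=C(C)C | intermediate
5 | (2E)-5-[(2S,3S)-3-(hydroxymethyl)-2-methyloxiran-2-yl]-2-methylpent-2-en-1-ol | OC[C@@H]1O[C@@]1(C)CC/C=C(\C)CO | intermediate
6 | (2E)-5-[(2S,3S)-3-(hydroxymethyl)-2-methyloxiran-2-yl]-2-methylpent-2-enal | OC[C@@H]1O[C@@]1(C)CC/C=C(\C)C=O | intermediate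
7 | [(3S)-3-acetoxy-3,7-dimethyloct-6-en-1-yl]diethylborane (same spatial arrangement as 2; label changes because B ranks below C) | CC(=O)O[C@](C)(CCC=C(C)C)CCB(CC)CC | intermediate
8 | bis[(3R)-3-acetoxy-3,7-dimethyloct-6-en-1-yl]zinc | CC(=O)O[C@](C)(CCC=C(C)C)CC[Zn]CC[C@@](C)(CCC=C(C)C)OC(C)=O | intermediate
9 | (6R,9RS,10E)-9-hydroxy-13-[(2S,3S)-3-(hydroxymethyl)-2-methyloxiran-2-yl]-2,6,10-trimethyltrideca-2,10-dien-6-yl acetate | OC[C@@H]1O[C@@]1(C)CC/C=C(\C)C(O)CC[C@@](C)(CCC=C(C)C)OC(C)=O | intermediate
10 | (6R,10E)-13-[(2S,3R)-3-formyl-2-methyloxiran-2-yl]-2,6,10-trimethyl-9-oxotrideca-2,10-dien-6-yl acetate | O=C[C@@H]1O[C@@]1(C)CC/C=C(\C)C(=O)CC[C@@](C)(CCC=C(C)C)OC(C)=O | intermediate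
11 | (3S,4S,7E,12R)-12-acetoxy-3,4-epoxy-2-hydroxycembra-7,15-dien-9-one (C1/C2 mixture) | CC(=O)O[C@]1(C)CCC(C(C)=C)C(O)[C@@H]2O[C@@]2(C)CC/C=C(\C)C(=O)CC1 | intermediate
12 | (3R,4S,7E,12R)-12-acetoxy-3,4-epoxycembra-7,15-diene-2,9-dione (C1 mixture) | CC(=O)O[C@]1(C)CCC(C(C)=C)C(=O)[C@@H]2O[C@@]2(C)CC/C=C(\C)C(=O)CC1 | intermediate
13 | (3R,4S,7E,12R)-12-acetoxy-3,4-epoxycembra-1(15),7-diene-2,9-dione | CC(=O)O[C@]1(C)CCC(=C(C)C)C(=O)[C@@H]2O[C@@]2(C)CC/C=C(\C)C(=O)CC1 | intermediate
14 | (3R,4S,7E,9R,12R)-12-acetoxy-3,4-epoxy-9-hydroxycembra-1(15),7-dien-2-one (CNP0404804.1) | CC(=O)O[C@]1(C)CCC(=C(C)C)C(=O)[C@@H]2O[C@@]2(C)CC/C=C(\C)[C@H](O)CC1 | target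

## Step count and risks
Total steps: 8. Longest linear sequence: 7 (steps 2–8, from geraniol). No protecting groups are used.

**Step 6 (most likely to fail).**
- The ring closure is entropically slow.
- During that time the Lewis acid can open or rearrange the oxirane, ionise the tertiary acetate, or transfer methyl to the aldehyde.
- The fallback sets out from 10 and comes back at 11. It makes the same C1–C2 bond by umpolung instead of cationic activation.
- The isopropylidene group is the only electron-rich olefin of 10. Ene-type chlorination (NCS, cat. PhSeCl, CH2Cl2, rt) converts it into the transposed secondary allylic chloride F1 (terminus CH2=C(Me)–CHCl–, everything else as in 10).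
- Slow addition of F1 to CrCl2 in THF (intramolecular Nozaki–Hiyama allylation, high dilution) gives an allylchromium that carries the metal on the CH2 terminus.
- This species adds to the aldehyde through its γ-carbon C1. It delivers the same isopropenyl carbinol 11 with no strong Lewis acid present.

**Step 8.**
- The C2 ketone is an activated epoxy ketone and may be reduced alongside C9.
- The fallback sets out from 11 and comes back at 14. It reduces C9 while it is the only ketone in the molecule.
- (S)-Me-CBS with catecholborane (one extra equivalent for the free OH) converts 11 into the (9R)-2,9-diol F2.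
- TESCl/imidazole at −20 °C silylates the less hindered allylic C9–OH to give the 9-O-triethylsilyl ether F3.
- Dess–Martin oxidation gives the silylated isopropenyl ketone F4, which DBU conjugates to the silylated target F5.
- HF·pyridine/pyridine in THF at 0 °C then releases 14.

**Step 4.**
- The Ti/Zn medium meets a free epoxy alcohol.
- The hydroboration must also spare the trisubstituted olefin.
- The fallback sets out from 3 (using the same zinc reagent 8) and comes back at 10. It postpones the epoxidation until after the fragment union.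
- Geraniol 3 is acetylated (Ac2O, pyridine) to geranyl acetate F6.
- SeO2 in refluxing EtOH gives (2E,6E)-8-oxogeranyl acetate F7.
- Addition of 8 is now run with the (1S,2S)-bis(triflamide) ligand (Re-face attack) and gives the (9R)-hydroxy diacetate F8.
- K2CO3/MeOH at 0 °C removes only the primary allylic acetate to give the (9R)-dienediol F9.
- Katsuki–Sharpless epoxidation with L-(+)-DET oxidises only the primary allylic alcohol. The 9R secondary allylic alcohol is the slow-reacting enantiomer for L-(+)-tartrate.
- This gives the (9R)-epoxy diol F10, the 9R component of 9, which is oxidised as in step 5 to 10.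

## Further compounds
F1 | step 6 | allylic chloride: 10 with the Me2C=CH– terminus changed to CH2=C(Me)–CHCl– (C–Cl epimers) | O=C[C@@H]1O[C@@]1(C)CC/C=C(\C)C(=O)CC[C@@](C)(CCC(Cl)C(C)=C)OC(C)=O
F2 | step 8 | (3S,4S,7E,9R,12R)-12-acetoxy-3,4-epoxycembra-7,15-diene-2,9-diol (C1/C2 mixture) | CC(=O)O[C@]1(C)CCC(C(C)=C)C(O)[C@@H]2O[C@@]2(C)CC/C=C(\C)[C@H](O)CC1
F3 | step 8 | 9-O-triethylsilyl ether of F2 | CC(=O)O[C@]1(C)CCC(C(C)=C)C(O)[C@@H]2O[C@@]2(C)CC/C=C(\C)[C@H](O[Si](CC)(CC)CC)CC1
F4 | step 8 | (3R,4S,7E,9R,12R)-12-acetoxy-3,4-epoxy-9-(triethylsilyloxy)cembra-7,15-dien-2-one (C1 mixture) | CC(=O)O[C@]1(C)CCC(C(C)=C)C(=O)[C@@H]2O[C@@]2(C)CC/C=C(\C)[C@H](O[Si](CC)(CC)CC)CC1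
F5 | step 8 | 9-O-triethylsilyl ether of 14 | CC(=O)O[C@]1(C)CCC(=C(C)C)C(=O)[C@@H]2O[C@@]2(C)CC/C=C(\C)[C@H](O[Si](CC)(CC)CC)CC1
F6 | step 4 | geranyl acetate | CC(C)=CCC/C(C)=C/COC(C)=O
F7 | step 4 | (2E,6E)-8-oxogeranyl acetate | O=C/C(C)=C/CC/C(C)=C/COC(C)=O
F8 | step 4 | (2E,6E,8R,11R)-11-acetoxy-8-hydroxy-3,7,11,15-tetramethylhexadeca-2,6,14-trien-1-yl acetate | CC(=O)OC/C=C(\C)CC/C=C(\C)[C@H](O)CC[C@@](C)(CCC=C(C)C)OC(C)=O
F9 | step 4 | (2E,6E,8R,11R)-11-acetoxy-3,7,11,15-tetramethylhexadeca-2,6,14-triene-1,8-diol | OC/C=C(\C)CC/C=C(\C)[C@H](O)CC[C@@](C)(CCC=C(C)C)OC(C)=O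
F10 | step 4 | 9R epimer of 9 | OC[C@@H]1O[C@@]1(C)CC/C=C(\C)[C@H](O)CC[C@@](C)(CCC=C(C)C)OC(C)=O
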